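In a closed, stirred vessel at constant temperature, starting material and partner make product, and Saturday's flask ends near 0.0442 M, just 22.1% of its starting material.

| flask | starting material | partner | product | time |
|---|---|---|---|---|
| Saturday's | 0.200 M | 0.300 M |  |  |
| Monday's | 0.0800 M | 0.180 M |  |  |
| Wednesday's | 0.200 M | 0.900 M |  |  |
| Thursday's | 0.400 M | 0.300 M |  |  |
| Sunday's | 0.200 M | 0.300 M | 0.100 M | 36 h |

- Saturday's run (time / h: [product] / M): 1.3: 0.0102; 3.9: 0.0190; 7.5: 0.0291; 12: 0.0361; 17: 0.0394; 23: 0.0419; 29: 0.0437; 36: 0.0442
- Monday's run (time / h: [product] / M): 1.3: 0.0025; 3.9: 0.0060; 7.5: 0.0092; 12: 0.0150; 17: 0.0123; 23: 0.0191; 29: 0.0181; 36: 0.0212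
- Wednesday's run (time / h: [product] / M): 1.3: 0.0239; 3.9: 0.0433; 7.5: 0.0549; 12: 0.0636; 17: 0.0672; 23: 0.0684; 29: 0.0717; 36: 0.0696
- Thursday's run (time / h: [product] / M): 1.3: 0.0164; 3.9: 0.0368; 7.5: 0.0480; 12: 0.0589; 17: 0.0624; 23: 0.0627; 29: 0.0667; 36: 0.0678

(standard deviation of a reading: 0.001 M)

- Overall: starting material + partner -> product.
- Constant volume, constant temperature.
- "The second partner" is partner.
- An order is taken over about fifteen percent of the charge, up and down.
- A share of product counts the product that was charged too.

1. the power of [starting material] that the first rate follows, about the charge of the Saturday's run; measure it at two percent of starting material made into product (one fixed amount of product, the same in the runs compared)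
2. the power of [partner] that the first rate follows, about the charge of the Saturday's run; measure it at two percent of starting material made into product
3. product in the Sunday's run at 36 h, as a share of the starting material charged

Start from the rate. Saturday's first interval gives 0.00785 M h⁻¹, and from 17 h to 36 h the same flask gives 2.53 × 10⁻⁴ M h⁻¹, a fall by a factor of 31.1. Is product the brake? Wednesday's flask, between 3.9 h and 7.5 h, still makes 0.00322 M h⁻¹, which is 12.8 times Saturday's late rate on 3.00 times the partner, and it holds more product than Saturday's flask does late. So I read the slowing as following the clock, not the product.

That gives one number to carry: the stall time, the last reading divided by the first-interval rate, or the hours the first rate would need to make what the flask ends with. For Saturday's flask it is 5.63 h. Wednesday's is shorter at 3.79 h, while Thursday's, on 2.00 times the starting material, stays close at 5.37 h.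

First-interval rates give a power of 0.685 for starting material, Thursday's flask against Saturday's, and 0.775 for partner, Wednesday's flask against Saturday's. I put both near one, above these readings, because that interval already spans a quarter of Saturday's stall time and the scatter is 9.80% of Saturday's first reading.

Sunday's flask has Saturday's charge plus charged product, and I read the slowing as following the clock, so I add Saturday's first rate times Saturday's stall time, which is simply Saturday's last reading again, to what was charged and get 72.1%.

The forecast gives 0.95, 0.95 and 60%, holding that “the 0.100 M of charged product cuts the rate roughly fourfold”. My share stands 12 percentage points above its figure.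

    starting material + partner ⇌ product + by-product (0.1325 M⁻¹ h⁻¹, 0.05796 M⁻¹ h⁻¹)
    2 partner → lost reagent (0.2351 M⁻¹ h⁻¹)
    2 starting material → homo dimer (0.1786 M⁻¹ h⁻¹)

The flask gives powers of 1.1 for starting material and 1.1 for partner, and 70.1% for Sunday's run. That is 0.0401 M of new product in Sunday's flask, 0.907 of Saturday's last reading. Divided by Saturday's stall time, it asks for a first rate of 0.00712 M h⁻¹ in Sunday's flask, against Saturday's first-interval 0.00785 M h⁻¹. Thursday's rate where two percent of Saturday's starting material have turned, 0.014 M h⁻¹, times Saturday's stall time gives 0.0813 M, against Thursday's last reading of 0.0678 M.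

Readings and results were generated by integration from invented constants; the scatter is artificial.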